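**Two flasks.** I froze one number. The alder run, whose recipe stands with the others below, held Pdt at 43.2% of its charged Sbt at 18 h, and I call this ratio of c(Pdt) at that time to c(Sbt) charged the end share.

| flask | Sbt | Ctl | time |
|---|---|---|---|
| alder | 0.600 M | 0.00120 M |  |
| elm | 0.240 M | 0.00120 M |  |
| oak | 1.80 M | 0.00120 M |  |
| ash | 1.20 M | 0.00360 M | 18 h |

| run | time / h | [Pdt] / M |
|---|---|---|
| alder run | 0.72 | 0.027 |
| alder run | 1.4 | 0.045 |
| alder run | 2.6 | 0.072 |
| alder run | 5.0 | 0.126 |
| alder run | 9.5 | 0.203 |
| alder run | 18 | 0.259 |
| elm run | 0.72 | 0.003 |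
| elm run | 1.4 | 0.019 |
| elm run | 2.6 | 0.030 |
| elm run | 5.0 | 0.051 |
| elm run | 9.5 | 0.074 |
| elm run | 18 | 0.106 |
| oak run | 0.72 | 0.069 |
| oak run | 1.4 | 0.132 |
| oak run | 2.6 | 0.219 |
| oak run | 5.0 | 0.386 |
| oak run | 9.5 | 0.598 |
| oak run | 18 | 0.751 |

(scatter of a reading: 0.005 M)

1. the exponent of [Sbt] in the starting rate at the charge of the alder run (at the point where two percent of the Sbt have become Pdt) (one fixed amount of Pdt, the same in the runs compared)
2. Pdt in the ash run at 18 h, as a share of the Sbt charged

- Overall: Sbt -> Pdt, with Ctl as catalyst.
- Constant volume, constant temperature.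
- An order is taken over about fifteen percent of the charge, up and down.

**Its neighbour.** The oak run had the same c(Ctl) as the alder run, 0.00120 M, and its end share was 41.7%. At 18 h oak read 0.751 M against 0.259 M in alder because its charge was larger, by a factor of 3.00, and the end shares of the two were close. At 2.6 h, the Pdt of oak over that of alder gave an exponent of 1.01 in Sbt between those two charges, taken at one time and not at one amount of Pdt, a reading that carries the scatter.

**My reckoning.** I committed to an order of 1. The ash run, however, has 3.00 times the c(Ctl) of alder, while elm and oak stood at 0.00120 M and 0.00120 M, the same as alder. So I kept the alder end share as a reference for ash, not as a forecast.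

**The forecast.** The forecast gave an order of 1 and 52% for the ash run, above the alder end share. Its choice was plain: “I favour equilibrium, the simpler explanation”.

**The result.** The ash run held Pdt at 57.5% of the Sbt charged at 18 h, and the order at the alder charge was 1.0; the steps were these:

    2 Ctl ⇌ Ctl2, settled at all times (1240 /M)
    Ctl + Sbt → Pdt + Ctl (166.3 /M/h)
    Ctl + Z → E
    Pdt → X (0.03960 /h)

A fit in which the product speeds the reaction had put the ash run at 70.4%. The ash share was 1.33 times the alder end share, on 3.00 times the Ctl and 2.00 times the Sbt. Applied to the elm run, the alder end share gives 0.104 M, and elm read 0.106 M.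

The runs were computed with made-up constants, and the scatter is random.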